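**Retrosynthetic overview**

1. Target ⇐ C7‑selective angeloylation of the 7,9‑anti diol ⇐ hydroxyl‑directed reduction of the 7‑hydroxy‑9‑ketone ⇐ aldol closure of the seven‑membered ring (C7–C8).
2. Six‑membered ring ⇐ aldol condensation of a cis‑1,3‑acetyl/formyl cyclobutane, then Me2CuLi to set C3.
3. Cyclobutane (key step) ⇐ oxidative coupling of the two α‑carbons of a 1,6‑bis‑enolate (C10–C11): two enolate carbons are joined after one is oxidised to an electrophilic α‑keto radical. The bis‑enolate comes from a dianionic oxy‑Cope shift (C4–C5) of a 1,2‑divinyl diol.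
4. Diol ⇐ biacetyl + two E‑alkenyllithiums; the C6 quaternary stereocentre ⇐ Pd‑catalysed asymmetric allylation of nitromethane (a formyl anion equivalent) with isoprene monoepoxide.
5. Ring order: cyclobutane, then six‑membered ring, then seven‑membered ring.

Convention (one line): longipinane numbering is used for the tricycle – C1 ketone, C2, C3 (methyl), cyclobutane C4–C5–C11–C10 (C10 carries a methyl), C6 quaternary (CH3 and CH2OAc), bridge C7–C8–C9; configurations are those of the given SMILES.

**Route**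

Step 1
Reactants: 1 2‑methyl‑2‑vinyloxirane (racemic), 2 nitromethane
Product: 3 (S)‑2‑methyl‑2‑(nitromethyl)but‑3‑en‑1‑ol
Conditions: Pd2(dba)3·CHCl3 (1 mol %), DACH‑phenyl Trost ligand (3 mol %, the enantiomer that gives S), 2 (5 equiv), CH2Cl2, rt
Reagents that add atoms: none
Why: Trost‑type dynamic kinetic asymmetric allylic alkylation, in which the interconverting π‑allyl complexes of zerovalent palladium are attacked at the tertiary terminus by the nitronate generated by the liberated alkoxide, so the ligand sets the quaternary C6 stereocentre.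

Step 2
Reactants: 3 (S)‑2‑methyl‑2‑(nitromethyl)but‑3‑en‑1‑ol
Product: 4 (S)‑tert‑butyldimethyl{[2‑methyl‑2‑(nitromethyl)but‑3‑en‑1‑yl]oxy}silane
Conditions: TBSCl, imidazole, DMF, rt
Reagents that add atoms: tert‑butyldimethylsilyl chloride CC(C)(C)[Si](C)(C)Cl
Why: Standard imidazole‑mediated silylation masks the primary hydroxyl for the basic and organometallic steps and touches no stereocentre.

Step 3
Reactants: 4 (S)‑tert‑butyldimethyl{[2‑methyl‑2‑(nitromethyl)but‑3‑en‑1‑yl]oxy}silane
Product: 6 (R)‑2‑{[(tert‑butyldimethylsilyl)oxy]methyl}‑2‑methylbut‑3‑enal, via potassium nitronate 5 (not isolated)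
Conditions: KOtBu, THF, 0 °C; then dimethyldioxirane (1.0 equiv, acetone), −78 to 0 °C
Reagents that add atoms: dimethyldioxirane CC1(C)OO1
Why: Oxidative Nef reaction in which the nitronate is oxygenated at carbon and loses nitrite to give an aldehyde that has a quaternary α‑carbon and so cannot enolise or epimerise.

Step 4
Reactants: 6 (R)‑2‑{[(tert‑butyldimethylsilyl)oxy]methyl}‑2‑methylbut‑3‑enal
Product: 7 (S,E)‑tert‑butyl{[2‑(2‑iodovinyl)‑2‑methylbut‑3‑en‑1‑yl]oxy}dimethylsilane
Conditions: CrCl2 (6 equiv), CHI3 (2 equiv), THF, 0 °C to rt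
Reagents that add atoms: iodoform IC(I)I
Why: Takai olefination, where the geminal dichromium reagent adds to the aldehyde and eliminates to the E‑iodoalkene, the E preference being reinforced by the bulky quaternary neighbour.

Step 5
Reactants: 7 (S,E)‑tert‑butyl{[2‑(2‑iodovinyl)‑2‑methylbut‑3‑en‑1‑yl]oxy}dimethylsilane, 8 butane‑2,3‑dione
Product: 10 (4E,6S)‑6‑{[(tert‑butyldimethylsilyl)oxy]methyl}‑3‑hydroxy‑3,6‑dimethylocta‑4,7‑dien‑2‑one (both C3 epimers), via alkenyllithium 9 (not isolated)
Conditions: t‑BuLi (2.0 equiv), Et2O, −78 °C; then cannulated into 8 (5 equiv), THF, −78 °C; H2O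
Reagents that add atoms: none
Why: Iodine–lithium exchange proceeds with retention of the E geometry and the alkenyllithium adds once to the excess 1,2‑diketone (inverse addition); the new carbinol centre is uncontrolled but becomes trigonal in step 8.

Step 6
Reactants: 11 1,1‑diethoxybut‑2‑yne
Product: 13 (E)‑1,1‑diethoxy‑3‑iodobut‑2‑ene, via alkenylzirconocene 12 (not isolated)
Conditions: (C5H5)2Zr(H)Cl, THF, rt; then I2, 0 °C
Reagents that add atoms: iodine II
Why: Hydrozirconation is a syn addition that places zirconium on the less hindered methyl‑bearing carbon, and iodinolysis occurs with retention, so the acetal carbon and iodine end up trans.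

Step 7
Reactants: 10 (4E,6S)‑6‑{[(tert‑butyldimethylsilyl)oxy]methyl}‑3‑hydroxy‑3,6‑dimethylocta‑4,7‑dien‑2‑one, 13 (E)‑1,1‑diethoxy‑3‑iodobut‑2‑ene
Product: 15 (2E,6E,8S)‑8‑{[(tert‑butyldimethylsilyl)oxy]methyl}‑1,1‑diethoxy‑3,4,5,8‑tetramethyldeca‑2,6,9‑triene‑4,5‑diol (mixture of C4/C5 diastereomers), via alkenyllithium 14 (not isolated)
Conditions: 13 (3 equiv), t‑BuLi (6 equiv), Et2O, −78 °C; then 10, THF, −78 to −20 °C; H2O
Reagents that add atoms: none
Why: The second alkenyllithium (the first equivalent removes the hydroxyl proton) adds to the remaining ketone with help from chelation to the neighbouring alkoxide, giving a 1,2‑divinyl diol whose carbinol diastereomers all converge in step 8.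

Step 8 (key step)
Reactants: 15 (2E,6E,8S)‑8‑{[(tert‑butyldimethylsilyl)oxy]methyl}‑1,1‑diethoxy‑3,4,5,8‑tetramethyldeca‑2,6,9‑triene‑4,5‑diol
Product: 18 1,1'‑{(1R,2S,3S,4R)‑3‑[(2S)‑1‑{[tert‑butyl(dimethyl)silyl]oxy}‑2‑methylbut‑3‑en‑2‑yl]‑2‑(diethoxymethyl)‑1‑methylcyclobutane‑1,4‑diyl}di(ethan‑1‑one), via dipotassium dialkoxide 16 (not isolated), via dipotassium bis‑enolate 17 (not isolated)
Conditions: KH (2.5 equiv), 18‑crown‑6 (2.5 equiv), THF, 0 °C to rt; then FeCl3 (2.2 equiv), DMF, −78 to 0 °C
Reagents that add atoms: none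
Why: Proposed new method: the dialkoxide undergoes a dianion‑accelerated oxy‑Cope shift through a chair transition state with both E substituents equatorial (this fixes the trans C4/C5 relationship; attack at C5 anti to the CH2OTBS group of the C6 quaternary centre should give only modest facial selectivity, and the minor, also enantiopure, facial isomer is removed by chromatography), and the regiodefined 1,6‑bis‑enolate is then joined at its two nucleophilic α‑carbons by one‑electron oxidation with FeCl3 (one enolate becomes an electrophilic α‑keto radical that adds to the other, and the resulting ketyl is oxidised), with allylic strain placing the acetal cis to the C10 methyl and each acetyl trans to its neighbour so that the all‑trans cyclobutane forms; the closest known reactions are dianionic oxy‑Cope rearrangements of 1,2‑divinyl diols and oxidative enolate couplings with trivalent iron or divalent copper, including closure of adipate bis‑enolates to trans‑cyclobutane‑1,2‑dicarboxylates.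

Step 9
Reactants: 18 all‑trans cyclobutane diketone acetal
Product: 21 (1R,5S,6R,7S)‑6‑acetyl‑7‑[(2S)‑1‑hydroxy‑2‑methylbut‑3‑en‑2‑yl]‑6‑methylbicyclo[3.1.1]hept‑3‑en‑2‑one, via keto aldehyde 19 (not isolated), via aldol adduct 20 (not isolated)
Conditions: 1 M HCl, THF, rt; then K2CO3, MeOH, rt to 40 °C
Reagents that add atoms: none
Why: Acid hydrolyses the acetal and the silyl ether, and base then effects an intramolecular aldol condensation in which only the methyl of the C11 acetyl can reach the cis‑1,3 aldehyde (the other acetyl would give a ring trans‑fused to the cyclobutane), any epimerisation at C4 or C11 being corrected because only the cis isomer cyclises.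

Step 10
Reactants: 21 bicyclic enone alcohol
Product: 22 (2S)‑2‑[(1R,5S,6R,7S)‑6‑acetyl‑6‑methyl‑2‑oxobicyclo[3.1.1]hept‑3‑en‑7‑yl]‑2‑methylbut‑3‑en‑1‑yl acetate
Conditions: Ac2O, pyridine, DMAP (cat.), CH2Cl2, 0 °C to rt
Reagents that add atoms: acetic anhydride CC(=O)OC(C)=O
Why: Nucleophile‑catalysed acetylation of the only hydroxyl installs the primary acetate of the target.

Step 11
Reactants: 22 bicyclic enone acetate
Product: 23 (2S)‑2‑[(1R,4R,5S,6R,7S)‑6‑acetyl‑4,6‑dimethyl‑2‑oxobicyclo[3.1.1]heptan‑7‑yl]‑2‑methylbut‑3‑en‑1‑yl acetate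
Conditions: Me2CuLi (from MeLi and CuI), Et2O, −78 to −40 °C; aq. NH4Cl
Reagents that add atoms: lithium dimethylcuprate [Li+].C[Cu-]C
Why: Gilman conjugate addition to the bicyclic enone occurs on the face of the three‑carbon bridge that is syn to the C5–H bridge and anti to the C10 bridge with its inward‑pointing methyl, which sets the C3 methyl stereocentre (R) as in the target.

Step 12
Reactants: 23 vinyl diketone acetate
Product: 25 ketol: 7‑hydroxylongipinane‑1,9‑dione with CH2OAc on C6 (3R,4S,5S,6S,7R,10R,11R), via keto aldehyde 24 (not isolated)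
Conditions: O3, CH2Cl2, −78 °C; PPh3; then DBU (0.2 equiv), 0 °C to rt
Reagents that add atoms: ozone [O-][O+]=O
Why: Ozonolysis unmasks the C7 aldehyde, and the reversible DBU‑mediated intramolecular aldol addition of the C9 methyl ketone (the only enolate that can reach the non‑enolisable aldehyde across the cis‑1,3‑disubstituted cyclobutane) closes the seven‑membered ring, the C7 hydroxyl settling trans to the larger CH2OAc group and cis to the methyl on C6.

Step 13
Reactants: 25 ketol
Product: 26 anti diol: 7,9‑dihydroxylongipinan‑1‑one with CH2OAc on C6 (3R,4S,5S,6S,7R,9R,10R,11R)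
Conditions: Me4NBH(OAc)3, MeCN/AcOH, −30 °C
Reagents that add atoms: none
Why: Saksena–Evans reduction, in which the C7 hydroxyl binds boron and delivers hydride intramolecularly to the C9 ketone to give the 1,3‑anti (trans) diol and hence the 9R carbinol, while the unassisted C1 ketone is not reduced by this weak hydride.

Step 14
Reactants: 26 anti diol, 27 angelic acid
Product: 29 target CNP0212099.1, via mixed anhydride 28 (not isolated)
Conditions: 27, 2,4,6‑trichlorobenzoyl chloride, Et3N, toluene, rt; then 26, 75 °C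
Reagents that add atoms: none
Why: Yamaguchi esterification through the mixed anhydride without DMAP avoids Z‑to‑E isomerisation to the tiglate and acylates the C7 hydroxyl in preference to the C9 hydroxyl, which is neopentyl to the cyclobutane bridgehead and the less accessible of the two.

**Compound list**

1 | 2‑methyl‑2‑vinyloxirane (racemic) | CC1(C=C)CO1 | starting material
2 | nitromethane | C[N+](=O)[O-] | starting material
3 | (S)‑2‑methyl‑2‑(nitromethyl)but‑3‑en‑1‑ol | [O-][N+](=O)C[C@@](C=C)(C)CO | intermediate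
4 | (S)‑TBS ether of 3 | [O-][N+](=O)C[C@@](C=C)(C)CO[Si](C)(C)C(C)(C)C | intermediate
5 | potassium nitronate of 4 | [K+].[O-][N+]([O-])=C[C@@](C=C)(C)CO[Si](C)(C)C(C)(C)C | intermediate
6 | (R)‑2‑{[(tert‑butyldimethylsilyl)oxy]methyl}‑2‑methylbut‑3‑enal | O=C[C@@](C=C)(C)CO[Si](C)(C)C(C)(C)C | intermediate
7 | (S,E)‑iodoalkene | I/C=C/[C@@](C=C)(C)CO[Si](C)(C)C(C)(C)C | intermediate
8 | butane‑2,3‑dione | CC(=O)C(C)=O | starting material
9 | alkenyllithium from 7 | [Li]/C=C/[C@@](C=C)(C)CO[Si](C)(C)C(C)(C)C | intermediate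
10 | (4E,6S)‑hydroxy ketone, both C3 epimers | CC(=O)C(C)(O)/C=C/[C@@](C=C)(C)CO[Si](C)(C)C(C)(C)C | intermediate
11 | 1,1‑diethoxybut‑2‑yne | CC#CC(OCC)OCC | starting material
12 | alkenylzirconocene chloride from 11 | CCOC(OCC)/C=C(\C)[Zr](Cl)(C1C=CC=C1)C1C=CC=C1 | intermediate
13 | (E)‑1,1‑diethoxy‑3‑iodobut‑2‑ene | CCOC(OCC)/C=C(\C)I | intermediate
14 | alkenyllithium from 13 | CCOC(OCC)/C=C(\C)[Li] | intermediate
15 | (2E,6E,8S)‑divinyl diol, mixture of C4/C5 diastereomers | CC(O)(/C=C/[C@@](C=C)(C)CO[Si](C)(C)C(C)(C)C)C(C)(O)/C(C)=C/C(OCC)OCC | intermediate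
16 | dipotassium dialkoxide of 15 | [K+].[K+].CC([O-])(/C=C/[C@@](C=C)(C)CO[Si](C)(C)C(C)(C)C)C(C)([O-])/C(C)=C/C(OCC)OCC | intermediate
17 | dipotassium 1,6‑bis‑enolate | [K+].[K+].CC([O-])=C(C)[C@@H](C(OCC)OCC)[C@@H](C=C(C)[O-])[C@@](C=C)(C)CO[Si](C)(C)C(C)(C)C | intermediate
18 | all‑trans cyclobutane (1R,2S,3S,4R; side chain 2S) | CC(=O)[C@]1(C)[C@@H](C(OCC)OCC)[C@@H]([C@H]1C(C)=O)[C@@](C=C)(C)CO[Si](C)(C)C(C)(C)C | intermediate
19 | cyclobutane keto aldehyde alcohol | CC(=O)[C@]1(C)[C@@H](C=O)[C@@H]([C@H]1C(C)=O)[C@@](C=C)(C)CO | intermediate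
20 | bicyclic aldol adduct (4‑hydroxy, either epimer) | CC(=O)[C@]2(C)[C@@H]3[C@@H]([C@H]2C(=O)CC3O)[C@@](C=C)(C)CO | intermediate
21 | (1R,5S,6R,7S)‑bicyclo[3.1.1]hept‑3‑en‑2‑one alcohol | CC(=O)[C@]2(C)[C@@H]3[C@@H]([C@H]2C(=O)C=C3)[C@@](C=C)(C)CO | intermediate
22 | acetate of 21 | CC(=O)[C@]2(C)[C@@H]3[C@@H]([C@H]2C(=O)C=C3)[C@@](C=C)(C)COC(C)=O | intermediate
23 | (1R,4R,5S,6R,7S)‑4‑methyl bicyclic diketone acetate | CC(=O)[C@]2(C)[C@@H]3[C@@H]([C@H]2C(=O)C[C@H]3C)[C@@](C=C)(C)COC(C)=O | intermediate
24 | keto aldehyde from ozonolysis of 23 | CC(=O)[C@]2(C)[C@@H]3[C@@H]([C@H]2C(=O)C[C@H]3C)[C@@](C=O)(C)COC(C)=O | intermediate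
25 | ketol (7‑hydroxylongipinane‑1,9‑dione, CH2OAc on C6) | O[C@@H]1CC(=O)[C@]2(C)[C@@H]3[C@@H]([C@H]2C(=O)C[C@H]3C)[C@@]1(C)COC(C)=O | intermediate
26 | anti diol (7,9‑dihydroxylongipinan‑1‑one, CH2OAc on C6) | O[C@@H]1C[C@@H](O)[C@]2(C)[C@@H]3[C@@H]([C@H]2C(=O)C[C@H]3C)[C@@]1(C)COC(C)=O | intermediate
27 | angelic acid ((Z)‑2‑methylbut‑2‑enoic acid) | C/C=C(/C)C(=O)O | starting material
28 | angelic 2,4,6‑trichlorobenzoic anhydride | C/C=C(/C)C(=O)OC(=O)c1c(Cl)cc(Cl)cc1Cl | intermediate
29 | CNP0212099.1 | C/C=C(/C)C(=O)O[C@@H]1C[C@@H](O)[C@]2(C)[C@@H]3[C@@H]([C@H]2C(=O)C[C@H]3C)[C@@]1(C)COC(C)=O | target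

**Step count**

Total: 14 steps. Longest linear sequence: 13 steps (steps 1–5 and 7–14; step 6 is a one‑step side branch).

**Three steps most likely to fail, with fallbacks**

Step 8 is the largest risk. Closing a cyclobutane by oxidative enolate coupling may lose out to oligomerisation or α‑chlorination. The hindered dialkoxide may also partly fragment into two enone radical anions, which would erode the chair stereospecificity. Facial selectivity relative to the C6 quaternary centre rests only on methyl versus vinyl discrimination and may be close to 1:1; this costs yield, not enantiopurity, because both isomers are enantiopure and separable at 18 or 21. The fallback sets out from 15. The oxy‑Cope shift is run as before but the bis‑enolate is quenched with Me3SiCl to isolate the bis(trimethylsilyl enol ether) F1. F1 is then cyclised by radical‑cation coupling with (NH4)2Ce(NO3)6 and NaHCO3 in MeCN at −30 °C (oxidation of one silyl enol ether gives the α‑keto radical, which closes on the other). This returns to the route at 18.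

Step 12 is the second risk. The seven‑membered aldol may stall at the open keto aldehyde, dehydrate, or give the wrong C7 epimer. The fallback sets out from 23. After the same ozonolysis, piperidinium acetate in hot benzene drives the condensation through to the cycloheptenone F2 (longipin‑7‑ene‑1,9‑dione with CH2OAc on C6). Copper‑catalysed conjugate borylation (bis(pinacolato)diboron, CuCl, NaOtBu, MeOH) adds boron to C7 from the face anti to the CH2OAc group to give the boronate F3. Oxidation with NaBO3·4H2O, with retention, returns to the route at 25.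

Step 14 is the third risk. The C7 and C9 hydroxyls are both neopentyl, so regioselective angeloylation is not assured. The fallback sets out from 25 and skips step 13. An Evans–Tishchenko reduction with pent‑4‑enal and catalytic SmI2 delivers hydride from the C7 hemiacetal and gives the anti 9‑hydroxy 7‑pent‑4‑enoate F4, so the two oxygens are differentiated as the C9 stereocentre is set. Silylation with TBSOTf and 2,6‑lutidine gives the 9‑silyl ether F5. Iodolactonisation of the pentenoate with I2 and NaHCO3 in aqueous THF frees the C7 hydroxyl to give the alcohol F6. Esterification with mixed anhydride 28 gives the 7‑angelate 9‑silyl ether F7, and HF·pyridine removes the silyl group to reach 29.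

**Further compounds**

F1 | step 8 | bis(trimethylsilyl enol ether) of the 1,6‑diketone | CC(O[Si](C)(C)C)=C(C)[C@@H](C(OCC)OCC)[C@@H](C=C(C)O[Si](C)(C)C)[C@@](C=C)(C)CO[Si](C)(C)C(C)(C)C
F2 | step 12 | cycloheptenone (longipin‑7‑ene‑1,9‑dione, CH2OAc on C6) | C1=CC(=O)[C@]2(C)[C@@H]3[C@@H]([C@H]2C(=O)C[C@H]3C)[C@@]1(C)COC(C)=O
F3 | step 12 | 7‑(pinacolboryl)longipinane‑1,9‑dione, CH2OAc on C6 | CC1(C)OB(OC1(C)C)[C@@H]2CC(=O)[C@]3(C)[C@@H]4[C@@H]([C@H]3C(=O)C[C@H]4C)[C@@]2(C)COC(C)=O
F4 | step 14 | 9‑hydroxy 7‑pent‑4‑enoate | C=CCCC(=O)O[C@@H]1C[C@@H](O)[C@]2(C)[C@@H]3[C@@H]([C@H]2C(=O)C[C@H]3C)[C@@]1(C)COC(C)=O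
F5 | step 14 | 9‑O‑TBS 7‑pent‑4‑enoate | C=CCCC(=O)O[C@@H]1C[C@@H](O[Si](C)(C)C(C)(C)C)[C@]2(C)[C@@H]3[C@@H]([C@H]2C(=O)C[C@H]3C)[C@@]1(C)COC(C)=O
F6 | step 14 | 9‑O‑TBS 7‑alcohol | O[C@@H]1C[C@@H](O[Si](C)(C)C(C)(C)C)[C@]2(C)[C@@H]3[C@@H]([C@H]2C(=O)C[C@H]3C)[C@@]1(C)COC(C)=O
F7 | step 14 | 9‑O‑TBS 7‑angelate | C/C=C(/C)C(=O)O[C@@H]1C[C@@H](O[Si](C)(C)C(C)(C)C)[C@]2(C)[C@@H]3[C@@H]([C@H]2C(=O)C[C@H]3C)[C@@]1(C)COC(C)=O
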